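**Retrosynthetic overview**

1. Rings: A has its OH para to its ether oxygen and the CH2CH2 bridge ortho to it; B has its OH ortho to its ether oxygen; C is the para-phenylene; D is the meta-phenylene. The strategy rests on the ring A carbon that carries the ether oxygen to ring D. It sits ortho to the CH2CH2 bridge, a hindered ipso position of the kind a diaryl-λ3-iodane hands over readily to a phenoxide.
2. Last skeletal bond: ring A C–O(ring D), by aryl transfer from an aryl(2,4,6-trimethoxyphenyl)iodonium centre on ring A to the ring D phenoxide. This closes the 18-membered ring, the only ring formed in the route.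
3. The iodonium salt comes from the open-chain aryl iodide (ring A OTs, ring B OBn, ring D silyl ether) by mCPBA/TsOH and then 1,3,5-trimethoxybenzene.
4. Open chain: ring B–O–ring C by SNAr on 4-fluorobenzaldehyde; the ring C–ring D and ring A–ring B bridges by two Wittig olefinations, both alkenes saturated together by diimide.
5. End: tosylate cleavage, then hydrogenolysis of the benzyl ether.

Key step: step 12

Remarks on the chemistry:
- The ring B formyl group is reduced before the SNAr, so the diaryl ether never carries two aldehydes that would need to be told apart.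
- Ring D is carried as a triisopropylsilyl ether, which should tolerate TsOH (step 11) and hot aqueous acetate (step 10) and is still cleaved at once by fluoride.
- Both Wittig steps are assumed to give E/Z mixtures. These are used as such and their SMILES are written without alkene geometry.

**Route**

Step 1
Reactants: 1 5-hydroxy-2-iodobenzaldehyde
Product: 2 3-formyl-4-iodophenyl 4-methylbenzenesulfonate
Conditions: TsCl, Et3N, DMAP (cat.), CH2Cl2, 0 °C to rt
Reagents that add atoms: 4-methylbenzenesulfonyl chloride (TsCl), Cc1ccc(cc1)S(Cl)(=O)=O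
Why: O-sulfonylation of the phenol under amine base leaves the aldehyde and the aryl iodide untouched and installs the electron-withdrawing group that ring A needs later.

Step 2
Reactants: 3 4-(benzyloxy)-3-hydroxybenzaldehyde
Product: 4 2-(benzyloxy)-5-(hydroxymethyl)phenol
Conditions: NaBH4, MeOH, 0 °C
Reagents that add atoms: none
Why: Borohydride reduction turns the ring B aldehyde into a benzylic alcohol, so that after step 3 only ring C carries a formyl group.

Step 3
Reactants: 4 2-(benzyloxy)-5-(hydroxymethyl)phenol; 5 4-fluorobenzaldehyde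
Product: 6 4-[2-(benzyloxy)-5-(hydroxymethyl)phenoxy]benzaldehyde
Conditions: K2CO3, DMF, 120 °C
Reagents that add atoms: none
Why: Nucleophilic aromatic substitution (SNAr) of the para-formyl-activated fluoride by the phenoxide, which K2CO3 forms selectively because the benzylic alcohol is far less acidic.

Step 4
Reactants: 7 3-hydroxybenzyl alcohol
Product: 8 (3-hydroxybenzyl)triphenylphosphonium bromide
Conditions: PPh3·HBr, MeCN, reflux
Reagents that add atoms: triphenylphosphine hydrobromide, Br.c1ccc(cc1)P(c1ccccc1)c1ccccc1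
Why: Acid-promoted substitution of the benzylic hydroxyl (through the benzylic bromide) by triphenylphosphine gives the phosphonium salt in one operation, and the phenol does not take part.

Step 5
Reactants: 8 (3-hydroxybenzyl)triphenylphosphonium bromide
Product: 9 triphenyl{3-[(triisopropylsilyl)oxy]benzyl}phosphonium bromide
Conditions: TIPSCl, imidazole, CH2Cl2, rt; aq. NaBr wash
Reagents that add atoms: chlorotriisopropylsilane (TIPSCl), CC(C)[Si](Cl)(C(C)C)C(C)C
Why: Imidazole-mediated silylation of the phenol, the only nucleophilic site of the salt.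

Step 6
Reactants: 9 triphenyl{3-[(triisopropylsilyl)oxy]benzyl}phosphonium bromide; 6 4-[2-(benzyloxy)-5-(hydroxymethyl)phenoxy]benzaldehyde
Product: 11 {4-(benzyloxy)-3-[4-(2-{3-[(triisopropylsilyl)oxy]phenyl}ethenyl)phenoxy]phenyl}methanol (E/Z mixture), via phosphonium ylide 10 (not isolated)
Conditions: 9, NaN(SiMe3)2, THF, 0 °C; then 6, 0 °C to rt
Reagents that add atoms: none
Why: Wittig olefination of the ring C aldehyde by a semi-stabilised benzylic ylide, which is too weak a base to be quenched by the free benzylic alcohol; the alkene geometry does not matter because step 10 saturates it.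

Step 7
Reactants: 11 {4-(benzyloxy)-3-[4-(2-{3-[(triisopropylsilyl)oxy]phenyl}ethenyl)phenoxy]phenyl}methanol
Product: 12 {3-[2-(4-{2-(benzyloxy)-5-(bromomethyl)phenoxy}phenyl)ethenyl]phenoxy}triisopropylsilane (E/Z mixture)
Conditions: CBr4, PPh3, CH2Cl2, 0 °C
Reagents that add atoms: tetrabromomethane, BrC(Br)(Br)Br
Why: Appel bromination converts the benzylic alcohol under neutral conditions that the silyl ether, the benzyl ether and the alkene tolerate; the bromide is used at once.

Step 8
Reactants: 12 {3-[2-(4-{2-(benzyloxy)-5-(bromomethyl)phenoxy}phenyl)ethenyl]phenoxy}triisopropylsilane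
Product: 13 {4-(benzyloxy)-3-[4-(2-{3-[(triisopropylsilyl)oxy]phenyl}ethenyl)phenoxy]benzyl}triphenylphosphonium bromide
Conditions: PPh3, toluene, 80 °C
Reagents that add atoms: triphenylphosphine, c1ccc(cc1)P(c1ccccc1)c1ccccc1
Why: SN2 quaternisation of triphenylphosphine by the reactive benzylic bromide.

Step 9
Reactants: 13 {4-(benzyloxy)-3-[4-(2-{3-[(triisopropylsilyl)oxy]phenyl}ethenyl)phenoxy]benzyl}triphenylphosphonium bromide; 2 3-formyl-4-iodophenyl 4-methylbenzenesulfonate
Product: 15 3-[2-(4-(benzyloxy)-3-{4-[2-(3-{[triisopropylsilyl]oxy}phenyl)ethenyl]phenoxy}phenyl)ethenyl]-4-iodophenyl 4-methylbenzenesulfonate (E/Z mixture at both alkenes), via phosphonium ylide 14 (not isolated)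
Conditions: 13, NaN(SiMe3)2 (slight deficit), THF, 0 °C; then 2, −78 °C to rt
Reagents that add atoms: none
Why: Wittig olefination in which the preformed ylide adds to the aldehyde much faster than it could attack the aryl sulfonate or the aryl iodide, and no free amide base remains to do so.

Step 10
Reactants: 15 3-[2-(4-(benzyloxy)-3-{4-[2-(3-{[triisopropylsilyl]oxy}phenyl)ethenyl]phenoxy}phenyl)ethenyl]-4-iodophenyl 4-methylbenzenesulfonate
Product: 16 3-[2-(4-(benzyloxy)-3-{4-[2-(3-{[triisopropylsilyl]oxy}phenyl)ethyl]phenoxy}phenyl)ethyl]-4-iodophenyl 4-methylbenzenesulfonate (open-chain aryl iodide)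
Conditions: TsNHNH2 (excess), NaOAc, DME/H2O, reflux
Reagents that add atoms: none
Why: Diimide reduction, in which diimide released from the sulfonyl hydrazide transfers H2 to both disubstituted alkenes in a concerted way and spares the aryl iodide, benzyl ether, tosylate and silyl ether that metal-catalysed hydrogenation would endanger.

Step 11
Reactants: 16 open-chain aryl iodide
Product: 18 (2,4,6-trimethoxyphenyl){2-[2-(4-(benzyloxy)-3-{4-[2-(3-{[triisopropylsilyl]oxy}phenyl)ethyl]phenoxy}phenyl)ethyl]-4-(tosyloxy)phenyl}iodonium 4-methylbenzenesulfonate, via hydroxy(tosyloxy)-λ3-iodane 17 (not isolated)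
Conditions: mCPBA, TsOH·H2O, MeCN, 50 °C; then 1,3,5-trimethoxybenzene, rt
Reagents that add atoms: 1,3,5-trimethoxybenzene, COc1cc(OC)cc(OC)c1; 4-methylbenzenesulfonic acid monohydrate, Cc1ccc(cc1)S(=O)(=O)O.O; mCPBA, OOC(=O)c1cccc(Cl)c1 (its oxygen stays only in intermediate 17)
Why: Peracid oxidation of the aryl iodide in the presence of TsOH gives the hydroxy(tosyloxy)-λ3-iodane, whose electrophilic trivalent iodine is attacked (electrophilic aromatic substitution) by the very nucleophilic 1,3,5-trimethoxybenzene, the known one-pot entry to aryl(2,4,6-trimethoxyphenyl)iodonium tosylates; acetonitrile without fluoroalcohol and prompt addition of the trimethoxybenzene should keep the less activated rings B, C and D out of the reaction.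

Step 12
Reactants: 18 ring A aryl(2,4,6-trimethoxyphenyl)iodonium tosylate
Product: 20 18-membered macrocyclic bis(bibenzyl) diaryl ether bearing ring A tosylate plus ring B benzyl ether, via aryloxy-λ3-iodane 19 (not isolated)
Conditions: Bu4NF, THF, rt; 18 added slowly by syringe pump (about 1 mM final)
Reagents that add atoms: none
Why: Fluoride cleaves the Si–O bond of 18 and the ring D phenoxide replaces tosylate on the trivalent iodine centre to give the neutral T-shaped aryloxy-λ3-iodane 19, which collapses by ligand coupling through a three-centre transition state at the ring A ipso carbon. The closest known reaction is the metal-free O-arylation of phenols with aryl(2,4,6-trimethoxyphenyl)iodonium salts at room temperature. The 18-membered ring closes by intramolecular ipso substitution at the sp2 carbon of ring A, with 2-iodo-1,3,5-trimethoxybenzene as the leaving group; no stereocentre is formed. The step needs transfer of ring A and not of the trimethoxyphenyl group, which the ortho CH2CH2 substituent and the para tosyloxy group of ring A, set against the electron-rich auxiliary aryl, should secure. It also needs ring closure to outrun intermolecular aryl transfer, which slow addition of 18 to dilute fluoride should secure, because iodine–oxygen ligand exchange is fast and reversible while the coupling is not.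

Step 13
Reactants: 20 macrocyclic ring A tosylate
Product: 21 macrocycle bearing free ring A phenol plus ring B benzyl ether
Conditions: KOH, MeOH/THF, 60 °C; then aq. HCl
Reagents that add atoms: none
Why: Base-mediated cleavage of the aryl sulfonate by attack at sulfur frees the ring A phenol, while diaryl ethers and the benzyl ether are inert to hydroxide.

Step 14
Reactants: 21 macrocyclic ring B benzyl ether
Product: 22 dihydroptychantol A
Conditions: H2 (1 atm), Pd/C, EtOAc/MeOH, rt
Reagents that add atoms: none
Why: Catalytic hydrogenolysis of the benzyl ether releases the ring B phenol; the diaryl ethers and the bibenzyl bridges are stable to these conditions.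

**Compound list**

1 | 5-hydroxy-2-iodobenzaldehyde | O=Cc1cc(O)ccc1I | starting material
2 | 3-formyl-4-iodophenyl 4-methylbenzenesulfonate | Cc1ccc(cc1)S(=O)(=O)Oc1ccc(I)c(C=O)c1 | intermediate
3 | 4-(benzyloxy)-3-hydroxybenzaldehyde | O=Cc1ccc(OCc2ccccc2)c(O)c1 | starting material
4 | 2-(benzyloxy)-5-(hydroxymethyl)phenol | OCc1ccc(OCc2ccccc2)c(O)c1 | intermediate
5 | 4-fluorobenzaldehyde | O=Cc1ccc(F)cc1 | starting material
6 | 4-[2-(benzyloxy)-5-(hydroxymethyl)phenoxy]benzaldehyde | O=Cc1ccc(cc1)Oc1cc(CO)ccc1OCc1ccccc1 | intermediate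
7 | 3-hydroxybenzyl alcohol | OCc1cccc(O)c1 | starting material
8 | (3-hydroxybenzyl)triphenylphosphonium bromide | Oc1cccc(C[P+](c2ccccc2)(c2ccccc2)c2ccccc2)c1.[Br-] | intermediate
9 | triphenyl{3-[(triisopropylsilyl)oxy]benzyl}phosphonium bromide | CC(C)[Si](C(C)C)(C(C)C)Oc1cccc(C[P+](c2ccccc2)(c2ccccc2)c2ccccc2)c1.[Br-] | intermediate
10 | ylide of 9, triphenyl{3-[(triisopropylsilyl)oxy]benzylidene}phosphorane | CC(C)[Si](C(C)C)(C(C)C)Oc1cccc(C=P(c2ccccc2)(c2ccccc2)c2ccccc2)c1 | intermediate (not isolated)
11 | {4-(benzyloxy)-3-[4-(2-{3-[(triisopropylsilyl)oxy]phenyl}ethenyl)phenoxy]phenyl}methanol, E/Z mixture | OCc1ccc(OCc2ccccc2)c(c1)Oc1ccc(cc1)C=Cc1cccc(c1)O[Si](C(C)C)(C(C)C)C(C)C | intermediate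
12 | benzylic bromide of 11, E/Z mixture | BrCc1ccc(OCc2ccccc2)c(c1)Oc1ccc(cc1)C=Cc1cccc(c1)O[Si](C(C)C)(C(C)C)C(C)C | intermediate
13 | benzyltriphenylphosphonium bromide from 12, E/Z mixture | [Br-].c1ccc(cc1)[P+](Cc1ccc(OCc2ccccc2)c(c1)Oc1ccc(cc1)C=Cc1cccc(c1)O[Si](C(C)C)(C(C)C)C(C)C)(c1ccccc1)c1ccccc1 | intermediate
14 | ylide of 13 | c1ccc(cc1)P(=Cc1ccc(OCc2ccccc2)c(c1)Oc1ccc(cc1)C=Cc1cccc(c1)O[Si](C(C)C)(C(C)C)C(C)C)(c1ccccc1)c1ccccc1 | intermediate (not isolated)
15 | open-chain bis-stilbene: ring A (I, OTs)–CH=CH–ring B (OBn)–O–ring C–CH=CH–ring D (OTIPS), E/Z mixture at both alkenes | Cc1ccc(cc1)S(=O)(=O)Oc1ccc(I)c(c1)C=Cc1ccc(OCc2ccccc2)c(c1)Oc1ccc(cc1)C=Cc1cccc(c1)O[Si](C(C)C)(C(C)C)C(C)C | intermediate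
16 | open-chain aryl iodide with both bridges saturated: ring A (I, OTs)–CH2CH2–ring B (OBn)–O–ring C–CH2CH2–ring D (OTIPS) | Cc1ccc(cc1)S(=O)(=O)Oc1ccc(I)c(c1)CCc1ccc(OCc2ccccc2)c(c1)Oc1ccc(cc1)CCc1cccc(c1)O[Si](C(C)C)(C(C)C)C(C)C | intermediate
17 | ring A hydroxy(tosyloxy)-λ3-iodane of 16 | Cc1ccc(cc1)S(=O)(=O)Oc1ccc(I(O)OS(=O)(=O)c2ccc(C)cc2)c(c1)CCc1ccc(OCc2ccccc2)c(c1)Oc1ccc(cc1)CCc1cccc(c1)O[Si](C(C)C)(C(C)C)C(C)C | intermediate (not isolated)
18 | ring A aryl(2,4,6-trimethoxyphenyl)iodonium tosylate with ring A OTs, ring B OBn, ring D OTIPS | COc1cc(OC)c([I+]c2ccc(OS(=O)(=O)c3ccc(C)cc3)cc2CCc2ccc(OCc3ccccc3)c(c2)Oc2ccc(cc2)CCc2cccc(c2)O[Si](C(C)C)(C(C)C)C(C)C)c(OC)c1.Cc1ccc(cc1)S(=O)(=O)[O-] | intermediate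
19 | aryloxy-λ3-iodane: ring D phenoxide bound to the iodine that carries ring A and the 2,4,6-trimethoxyphenyl group | COc1cc(OC)c(c(OC)c1)I1Oc2cccc(c2)CCc2ccc(cc2)Oc2cc(ccc2OCc2ccccc2)CCc2cc(OS(=O)(=O)c3ccc(C)cc3)ccc12 | intermediate (not isolated)
20 | 18-membered macrocycle, ring A tosylate, ring B benzyl ether | Cc1ccc(cc1)S(=O)(=O)Oc1ccc2c(c1)CCc1ccc(OCc3ccccc3)c(c1)Oc1ccc(cc1)CCc1cccc(c1)O2 | intermediate
21 | macrocycle, free ring A phenol, ring B benzyl ether | Oc1ccc2c(c1)CCc1ccc(OCc3ccccc3)c(c1)Oc1ccc(cc1)CCc1cccc(c1)O2 | intermediate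
22 | dihydroptychantol A (no stereocentres) | Oc1ccc2c(c1)CCc1ccc(O)c(c1)Oc1ccc(cc1)CCc1cccc(c1)O2 | target

**Step count**

Total: 14 steps. Longest linear sequence: 11 steps (from 3 through steps 2, 3, 6–14; the same length from 7 through steps 4–14).

**Steps most likely to fail**

Step 12 (macrocyclization). Intermolecular aryl transfer could outpace ring closure and give oligomers. Adventitious hydroxide could also take the aryl group, or the trimethoxyphenyl group could be transferred in place of ring A. Fallback, copper-mediated oxidative C–O coupling (Chan–Lam): setting out from 16, Miyaura borylation (B2pin2, PdCl2(dppf), KOAc, dioxane, 80 °C; the aryl tosylate is inert to this catalyst) would give the ring A pinacol boronate F1. NaIO4/NH4OAc in acetone–water would release the ring A boronic acid F2. Acetic-acid-buffered Bu4NF in THF at 0 °C would free the ring D phenol to give the hydroxy boronic acid F3. Cu(OAc)2, pyridine, 4 Å molecular sieves, CH2Cl2 under air at high dilution should then close the diaryl ether and come back to the route at 20.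

Step 11 (iodonium formation). The freshly formed hydroxy(tosyloxy)-λ3-iodane could attack ring B of its own molecule before the trimethoxybenzene is added, closing a seven-membered cyclic iodonium. The peracid/acid medium could also degrade the electron-rich rings or erode the silyl ether. Fallback, no oxidant and no iodonium: setting out from 16, acetic-acid-buffered Bu4NF (THF, 0 °C) would give the open-chain iodo phenol F4. Intramolecular Ullmann ether synthesis (CuI, N,N-dimethylglycine, Cs2CO3, dioxane, 90 °C, high dilution) should then close the ring directly and come back to the route at 20, bypassing 18.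

Step 10 (double diimide reduction). Two stilbene units must both be saturated by a reagent that also disproportionates, so saturation could stall. Long heating in aqueous acetate could also slowly cleave the silyl ether. Fallback, saturate the first alkene before iodine enters the molecule: setting out from 11, hydrogenation over Pd/C poisoned with 2,2'-bipyridyl (H2, THF, rt; the nitrogen base suppresses hydrogenolysis of the aryl benzyl ether) would give the bibenzyl alcohol F5. Appel bromination (CBr4, PPh3) would give the bromide F6 and PPh3 in toluene the phosphonium bromide F7. NaN(SiMe3)2 would give the ylide F8, and Wittig reaction with 2 the mono-stilbene F9. The single remaining alkene would be reduced by diimide generated at room temperature from 2-nitrobenzenesulfonyl hydrazide and Et3N in CH2Cl2, coming back to the route at 16.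

**Further compounds**

F1 | step 12 | ring A pinacol boronate of the open chain (OTs, OBn, OTIPS retained) | Cc1ccc(cc1)S(=O)(=O)Oc1ccc(B2OC(C)(C)C(C)(C)O2)c(c1)CCc1ccc(OCc2ccccc2)c(c1)Oc1ccc(cc1)CCc1cccc(c1)O[Si](C(C)C)(C(C)C)C(C)C
F2 | step 12 | ring A boronic acid of the open chain (OTs, OBn, OTIPS retained) | Cc1ccc(cc1)S(=O)(=O)Oc1ccc(B(O)O)c(c1)CCc1ccc(OCc2ccccc2)c(c1)Oc1ccc(cc1)CCc1cccc(c1)O[Si](C(C)C)(C(C)C)C(C)C
F3 | step 12 | ring A boronic acid with free ring D phenol | Cc1ccc(cc1)S(=O)(=O)Oc1ccc(B(O)O)c(c1)CCc1ccc(OCc2ccccc2)c(c1)Oc1ccc(cc1)CCc1cccc(O)c1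
F4 | step 11 | open-chain ring A iodide with free ring D phenol | Cc1ccc(cc1)S(=O)(=O)Oc1ccc(I)c(c1)CCc1ccc(OCc2ccccc2)c(c1)Oc1ccc(cc1)CCc1cccc(O)c1
F5 | step 10 | {4-(benzyloxy)-3-[4-(2-{3-[(triisopropylsilyl)oxy]phenyl}ethyl)phenoxy]phenyl}methanol | OCc1ccc(OCc2ccccc2)c(c1)Oc1ccc(cc1)CCc1cccc(c1)O[Si](C(C)C)(C(C)C)C(C)C
F6 | step 10 | benzylic bromide of F5 | BrCc1ccc(OCc2ccccc2)c(c1)Oc1ccc(cc1)CCc1cccc(c1)O[Si](C(C)C)(C(C)C)C(C)C
F7 | step 10 | benzyltriphenylphosphonium bromide from F6 | [Br-].c1ccc(cc1)[P+](Cc1ccc(OCc2ccccc2)c(c1)Oc1ccc(cc1)CCc1cccc(c1)O[Si](C(C)C)(C(C)C)C(C)C)(c1ccccc1)c1ccccc1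
F8 | step 10 | ylide of F7 | c1ccc(cc1)P(=Cc1ccc(OCc2ccccc2)c(c1)Oc1ccc(cc1)CCc1cccc(c1)O[Si](C(C)C)(C(C)C)C(C)C)(c1ccccc1)c1ccccc1
F9 | step 10 | mono-stilbene: ring A (I, OTs)–CH=CH–ring B, saturated ring C–ring D bridge, E/Z mixture | Cc1ccc(cc1)S(=O)(=O)Oc1ccc(I)c(c1)C=Cc1ccc(OCc2ccccc2)c(c1)Oc1ccc(cc1)CCc1cccc(c1)O[Si](C(C)C)(C(C)C)C(C)C
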